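**Assumption:** the target has no stereocentre and no stereogenic axis (each C-linked 2,4,6-trihydroxyphenyl ring is symmetric about its biaryl bond), so it is one achiral compound and no stereocontrol is needed.

**Retrosynthetic overview**
1. Target 13 ⇐ its nonadeca-O-methyl ether 12 by global demethylation; all eight rings are bought as arenes, none is built de novo.
2. 12 ⇐ central dibromide 10 (rings C and E) + two identical "wing" phenols 5 (rings A, B, B′), joined by a two-fold Ullmann etherification that uses the C2 symmetry.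
3. 10 ⇐ 2,6-dibromo-4-methoxyphenol 9 + boronic acid 8 (Chan–Lam); 8 ⇐ 2-chloro-1,3-dimethoxybenzene 6 by C–H borylation.
4. 5 ⇐ biaryl hydroquinone 3 + 2-iodo-1,3,5-trimethoxybenzene 4 (O-arylation at the less hindered hydroxyl).
5. 3 ⇐ 2,6-dimethoxy-1,4-benzoquinone 1 + 1,3,5-trimethoxybenzene 2: the B–B′ biaryl bond is made first, with the quinone serving as an electrophilic phenol (enolonium-type) equivalent toward a normally nucleophilic arene carbon.

**Step 1**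
Reactants: 1 2,6-dimethoxy-1,4-benzoquinone; 2 1,3,5-trimethoxybenzene (1.5 equiv)
Product: 3 2,6-dimethoxy-3-(2,4,6-trimethoxyphenyl)benzene-1,4-diol
Conditions: Sc(OTf)3 (10 mol%), HFIP/CH2Cl2, 0 °C → rt, Ar
Reagents that add atoms: none
Why: Lewis-acid-catalysed Friedel–Crafts-type conjugate (Michael) arylation of a quinone, in which scandium chelated between the C1 carbonyl and a flanking methoxy oxygen activates that carbonyl so that the only free ring carbons (C3/C5, equivalent) are its β-positions, and the adduct tautomerises to the hydroquinone with both hydroxyls free; no stereocentre is formed.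

**Step 2**
Reactants: 3 2,6-dimethoxy-3-(2,4,6-trimethoxyphenyl)benzene-1,4-diol; 4 2-iodo-1,3,5-trimethoxybenzene (1.2 equiv)
Product: 5 2,6-dimethoxy-4-(2,4,6-trimethoxyphenoxy)-3-(2,4,6-trimethoxyphenyl)phenol
Conditions: CuI (20 mol%), picolinic acid (40 mol%), K3PO4 (2.0 equiv), degassed DMSO, 95 °C, Ar
Reagents that add atoms: none
Why: Ullmann-type copper-catalysed O-arylation with a ligand system made for hindered partners, selective for the hydroxyl next to the aryl group because the other hydroxyl lies between two methoxy groups and would have to form a tetra-ortho-substituted ether with the 2,6-dimethoxyaryl iodide.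

**Step 3**
Reactants: 6 2-chloro-1,3-dimethoxybenzene
Product: 8 (4-chloro-3,5-dimethoxyphenyl)boronic acid, via aryl pinacol boronate 7 (not isolated)
Conditions: [Ir(OMe)(cod)]2 (1.5 mol%), 4,4′-di-tert-butyl-2,2′-bipyridine (3 mol%), B2pin2 (0.6 equiv), THF, 80 °C; then NaIO4 (3 equiv), aq. HCl (cat.), THF/H2O, rt
Reagents that add atoms: bis(pinacolato)diboron CC1(C)OB(OC1(C)C)B1OC(C)(C)C(C)(C)O1; water O
Why: Iridium-catalysed, sterically controlled C–H borylation goes to C5, the only C–H without an ortho substituent, and periodate cleavage of the pinacol unit in the same pot gives the free boronic acid.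

**Step 4**
Reactants: 8 (4-chloro-3,5-dimethoxyphenyl)boronic acid (2.5 equiv); 9 2,6-dibromo-4-methoxyphenol
Product: 10 1,3-dibromo-2-(4-chloro-3,5-dimethoxyphenoxy)-5-methoxybenzene
Conditions: Cu(OAc)2 (20 mol%), pyridine (3 equiv), 4 Å MS, CH2Cl2, O2 (1 atm), rt
Reagents that add atoms: none
Why: Chan–Lam oxidative O-arylation runs at room temperature, accepts 2,6-dihalophenols, and leaves both C–Br bonds and the C–Cl bond intact for the next step.

**Step 5**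
Reactants: 10 1,3-dibromo-2-(4-chloro-3,5-dimethoxyphenoxy)-5-methoxybenzene; 5 2,6-dimethoxy-4-(2,4,6-trimethoxyphenoxy)-3-(2,4,6-trimethoxyphenyl)phenol (2.4 equiv)
Product: 12 nonadeca-O-methyl ether of the target (2-(4-chloro-3,5-dimethoxyphenoxy)-5-methoxy-1,3-bis[2,6-dimethoxy-4-(2,4,6-trimethoxyphenoxy)-3-(2,4,6-trimethoxyphenyl)phenoxy]benzene), via mono-ether bromide 11 (not isolated)
Conditions: CuCl (50 mol%), 2,2,6,6-tetramethylheptane-3,5-dione (25 mol%), Cs2CO3 (4 equiv), NMP, 120 °C, Ar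
Reagents that add atoms: none
Why: Two-fold diketone-accelerated Ullmann diaryl ether synthesis, the usual way to join 2,6-dimethoxyphenols to aryl bromides, with the only free hydroxyl of 5 as nucleophile and the electron-rich, doubly ortho-flanked C–Cl bond inert to copper.

**Step 6**
Reactants: 12 nonadeca-O-methyl ether of the target
Product: 13 CNP0275555.0 (target)
Conditions: BBr3 (40 equiv), CH2Cl2, −78 °C → rt, 24 h; ice-water quench; reversed-phase HPLC under Ar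
Reagents that add atoms: none
Why: Lewis-acid ether cleavage (BBr3 demethylation) removes all nineteen O-methyl groups, while the diaryl ether, biaryl and aryl chloride bonds are inert to BBr3 and there is no stereocentre to disturb.

**Compound list**
1 | 2,6-dimethoxy-1,4-benzoquinone | COC1=CC(=O)C=C(OC)C1=O | starting material
2 | 1,3,5-trimethoxybenzene | COc1cc(OC)cc(OC)c1 | starting material
3 | 2,6-dimethoxy-3-(2,4,6-trimethoxyphenyl)benzene-1,4-diol | Oc1c(OC)cc(O)c(-c2c(OC)cc(OC)cc2OC)c1OC | intermediate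
4 | 2-iodo-1,3,5-trimethoxybenzene | COc1cc(OC)c(I)c(OC)c1 | starting material
5 | 2,6-dimethoxy-4-(2,4,6-trimethoxyphenoxy)-3-(2,4,6-trimethoxyphenyl)phenol | Oc1c(OC)cc(Oc2c(OC)cc(OC)cc2OC)c(-c2c(OC)cc(OC)cc2OC)c1OC | intermediate
6 | 2-chloro-1,3-dimethoxybenzene | COc1cccc(OC)c1Cl | starting material
7 | 2-(4-chloro-3,5-dimethoxyphenyl)-4,4,5,5-tetramethyl-1,3,2-dioxaborolane | COc1cc(B2OC(C)(C)C(C)(C)O2)cc(OC)c1Cl | intermediate (not isolated)
8 | (4-chloro-3,5-dimethoxyphenyl)boronic acid | COc1cc(B(O)O)cc(OC)c1Cl | intermediate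
9 | 2,6-dibromo-4-methoxyphenol | COc1cc(Br)c(O)c(Br)c1 | starting material
10 | 1,3-dibromo-2-(4-chloro-3,5-dimethoxyphenoxy)-5-methoxybenzene | COc1cc(Br)c(Oc2cc(OC)c(Cl)c(OC)c2)c(Br)c1 | intermediate
11 | 1-bromo-2-(4-chloro-3,5-dimethoxyphenoxy)-3-[2,6-dimethoxy-4-(2,4,6-trimethoxyphenoxy)-3-(2,4,6-trimethoxyphenyl)phenoxy]-5-methoxybenzene | COc1cc(Br)c(Oc2cc(OC)c(Cl)c(OC)c2)c(Oc2c(OC)cc(Oc3c(OC)cc(OC)cc3OC)c(-c3c(OC)cc(OC)cc3OC)c2OC)c1 | intermediate (not isolated)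
12 | nonadeca-O-methyl ether of the target | COc1cc(Oc2c(OC)cc(Oc3c(OC)cc(OC)cc3OC)c(-c3c(OC)cc(OC)cc3OC)c2OC)c(Oc2cc(OC)c(Cl)c(OC)c2)c(Oc2c(OC)cc(Oc3c(OC)cc(OC)cc3OC)c(-c3c(OC)cc(OC)cc3OC)c2OC)c1 | intermediate
13 | CNP0275555.0 | Oc1cc(O)c(Oc2cc(O)c(Oc3cc(O)cc(Oc4c(O)cc(Oc5c(O)cc(O)cc5O)c(-c5c(O)cc(O)cc5O)c4O)c3Oc3cc(O)c(Cl)c(O)c3)c(O)c2-c2c(O)cc(O)cc2O)c(O)c1 | target

**Step count:** 6 steps in total. Longest linear sequence: 4 steps (1 → 2 → 5 → 6); the core branch 3 → 4 → 5 → 6 is equally long.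

**Steps most likely to fail, with fallbacks**

Step 1 (quinone arylation) is the main risk. The arene may attack a methoxy-bearing carbon and displace methanol, or the product hydroquinone may exchange redox state with unreacted quinone. The fallback sets out from 2 and replaces the quinone by its monoketal. Commercial 3,4,5-trimethoxyphenol is oxidised with PhI(OAc)2 in MeOH to 3,4,4,5-tetramethoxycyclohexa-2,5-dien-1-one F1. F1 is coupled with 2 (BF3·OEt2 or perfluorobenzoic acid, HFIP) by attack next to the carbonyl and loss of methanol, giving 3,4,5-trimethoxy-2-(2,4,6-trimethoxyphenyl)phenol F2. F2 is O-arylated with 4 (CuI, picolinic acid, K3PO4, DMSO) to 1,2,3-trimethoxy-5-(2,4,6-trimethoxyphenoxy)-4-(2,4,6-trimethoxyphenyl)benzene F3. BCl3 (1.1 equiv, CH2Cl2, −20 °C) then cleaves the methoxy group flanked by two methoxy groups, and the route is rejoined at 5. This costs two extra steps, and the selectivity of the last cleavage against the neighbouring methoxy group next to the aryl ring would have to be checked.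

Step 2 (hindered, site-selective O-arylation of an air-sensitive hydroquinone) may stall or give mixtures. The fallback sets out from 3 and installs ring A by nucleophilic aromatic substitution instead of copper coupling. Compound 3 reacts at its less hindered hydroxyl with commercial 4-fluoro-3,5-dimethoxybenzaldehyde (Cs2CO3, DMSO, 110 °C) to give 4-[4-hydroxy-3,5-dimethoxy-2-(2,4,6-trimethoxyphenyl)phenoxy]-3,5-dimethoxybenzaldehyde F4. F4 (2.4 equiv) is coupled with 10 under the step 5 conditions, through the mono-ether bromide 4-[4-[3-bromo-2-(4-chloro-3,5-dimethoxyphenoxy)-5-methoxyphenoxy]-3,5-dimethoxy-2-(2,4,6-trimethoxyphenyl)phenoxy]-3,5-dimethoxybenzaldehyde F5, to the dialdehyde 2-(4-chloro-3,5-dimethoxyphenoxy)-5-methoxy-1,3-bis[4-(4-formyl-2,6-dimethoxyphenoxy)-2,6-dimethoxy-3-(2,4,6-trimethoxyphenyl)phenoxy]benzene F6. Dakin oxidation (H2O2, cat. H2SO4, MeOH, rt) proceeds through the bis(formate) 2-(4-chloro-3,5-dimethoxyphenoxy)-5-methoxy-1,3-bis[4-(4-formyloxy-2,6-dimethoxyphenoxy)-2,6-dimethoxy-3-(2,4,6-trimethoxyphenyl)phenoxy]benzene F7 to the bis-phenol 2-(4-chloro-3,5-dimethoxyphenoxy)-5-methoxy-1,3-bis[4-(4-hydroxy-2,6-dimethoxyphenoxy)-2,6-dimethoxy-3-(2,4,6-trimethoxyphenyl)phenoxy]benzene F8. F8 already carries the free para-hydroxyls of rings A and F, and BBr3 as in step 6 brings the route back at 13.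

Step 5 (two hindered Ullmann couplings on one ring) may stop at 11. The fallback sets out from 5 and builds ring C around an activated difluoride. Compound 5 (2.2 equiv) displaces both fluorides of commercial 2,6-difluoro-4-methoxybenzaldehyde (Cs2CO3, DMSO, 110 °C), through 2-fluoro-4-methoxy-6-[2,6-dimethoxy-4-(2,4,6-trimethoxyphenoxy)-3-(2,4,6-trimethoxyphenyl)phenoxy]benzaldehyde F9, to give 4-methoxy-2,6-bis[2,6-dimethoxy-4-(2,4,6-trimethoxyphenoxy)-3-(2,4,6-trimethoxyphenyl)phenoxy]benzaldehyde F10. Dakin oxidation (H2O2, cat. H2SO4, MeOH) proceeds through 4-methoxy-2,6-bis[2,6-dimethoxy-4-(2,4,6-trimethoxyphenoxy)-3-(2,4,6-trimethoxyphenyl)phenoxy]phenyl formate F11 to 4-methoxy-2,6-bis[2,6-dimethoxy-4-(2,4,6-trimethoxyphenoxy)-3-(2,4,6-trimethoxyphenyl)phenoxy]phenol F12. Chan–Lam coupling of F12 with 8 (Cu(OAc)2, pyridine, O2) returns to the route at 12; compounds 9 and 10 are then not needed.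

**Further compounds**
F1 | step 1 | 3,4,4,5-tetramethoxycyclohexa-2,5-dien-1-one | COC1=CC(=O)C=C(OC)C1(OC)OC
F2 | step 1 | 3,4,5-trimethoxy-2-(2,4,6-trimethoxyphenyl)phenol | Oc1cc(OC)c(OC)c(OC)c1-c1c(OC)cc(OC)cc1OC
F3 | step 1 | 1,2,3-trimethoxy-5-(2,4,6-trimethoxyphenoxy)-4-(2,4,6-trimethoxyphenyl)benzene | COc1cc(Oc2c(OC)cc(OC)cc2OC)c(-c2c(OC)cc(OC)cc2OC)c(OC)c1OC
F4 | step 2 | 4-[4-hydroxy-3,5-dimethoxy-2-(2,4,6-trimethoxyphenyl)phenoxy]-3,5-dimethoxybenzaldehyde | Oc1c(OC)cc(Oc2c(OC)cc(C=O)cc2OC)c(-c2c(OC)cc(OC)cc2OC)c1OC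
F5 | step 2 | 4-[4-[3-bromo-2-(4-chloro-3,5-dimethoxyphenoxy)-5-methoxyphenoxy]-3,5-dimethoxy-2-(2,4,6-trimethoxyphenyl)phenoxy]-3,5-dimethoxybenzaldehyde | COc1cc(Br)c(Oc2cc(OC)c(Cl)c(OC)c2)c(Oc2c(OC)cc(Oc3c(OC)cc(C=O)cc3OC)c(-c3c(OC)cc(OC)cc3OC)c2OC)c1
F6 | step 2 | 2-(4-chloro-3,5-dimethoxyphenoxy)-5-methoxy-1,3-bis[4-(4-formyl-2,6-dimethoxyphenoxy)-2,6-dimethoxy-3-(2,4,6-trimethoxyphenyl)phenoxy]benzene | COc1cc(Oc2c(OC)cc(Oc3c(OC)cc(C=O)cc3OC)c(-c3c(OC)cc(OC)cc3OC)c2OC)c(Oc2cc(OC)c(Cl)c(OC)c2)c(Oc2c(OC)cc(Oc3c(OC)cc(C=O)cc3OC)c(-c3c(OC)cc(OC)cc3OC)c2OC)c1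
F7 | step 2 | 2-(4-chloro-3,5-dimethoxyphenoxy)-5-methoxy-1,3-bis[4-(4-formyloxy-2,6-dimethoxyphenoxy)-2,6-dimethoxy-3-(2,4,6-trimethoxyphenyl)phenoxy]benzene | COc1cc(Oc2c(OC)cc(Oc3c(OC)cc(OC=O)cc3OC)c(-c3c(OC)cc(OC)cc3OC)c2OC)c(Oc2cc(OC)c(Cl)c(OC)c2)c(Oc2c(OC)cc(Oc3c(OC)cc(OC=O)cc3OC)c(-c3c(OC)cc(OC)cc3OC)c2OC)c1
F8 | step 2 | 2-(4-chloro-3,5-dimethoxyphenoxy)-5-methoxy-1,3-bis[4-(4-hydroxy-2,6-dimethoxyphenoxy)-2,6-dimethoxy-3-(2,4,6-trimethoxyphenyl)phenoxy]benzene | COc1cc(Oc2c(OC)cc(Oc3c(OC)cc(O)cc3OC)c(-c3c(OC)cc(OC)cc3OC)c2OC)c(Oc2cc(OC)c(Cl)c(OC)c2)c(Oc2c(OC)cc(Oc3c(OC)cc(O)cc3OC)c(-c3c(OC)cc(OC)cc3OC)c2OC)c1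
F9 | step 5 | 2-fluoro-4-methoxy-6-[2,6-dimethoxy-4-(2,4,6-trimethoxyphenoxy)-3-(2,4,6-trimethoxyphenyl)phenoxy]benzaldehyde | COc1cc(F)c(C=O)c(Oc2c(OC)cc(Oc3c(OC)cc(OC)cc3OC)c(-c3c(OC)cc(OC)cc3OC)c2OC)c1
F10 | step 5 | 4-methoxy-2,6-bis[2,6-dimethoxy-4-(2,4,6-trimethoxyphenoxy)-3-(2,4,6-trimethoxyphenyl)phenoxy]benzaldehyde | COc1cc(Oc2c(OC)cc(Oc3c(OC)cc(OC)cc3OC)c(-c3c(OC)cc(OC)cc3OC)c2OC)c(C=O)c(Oc2c(OC)cc(Oc3c(OC)cc(OC)cc3OC)c(-c3c(OC)cc(OC)cc3OC)c2OC)c1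
F11 | step 5 | 4-methoxy-2,6-bis[2,6-dimethoxy-4-(2,4,6-trimethoxyphenoxy)-3-(2,4,6-trimethoxyphenyl)phenoxy]phenyl formate | COc1cc(Oc2c(OC)cc(Oc3c(OC)cc(OC)cc3OC)c(-c3c(OC)cc(OC)cc3OC)c2OC)c(OC=O)c(Oc2c(OC)cc(Oc3c(OC)cc(OC)cc3OC)c(-c3c(OC)cc(OC)cc3OC)c2OC)c1
F12 | step 5 | 4-methoxy-2,6-bis[2,6-dimethoxy-4-(2,4,6-trimethoxyphenoxy)-3-(2,4,6-trimethoxyphenyl)phenoxy]phenol | COc1cc(Oc2c(OC)cc(Oc3c(OC)cc(OC)cc3OC)c(-c3c(OC)cc(OC)cc3OC)c2OC)c(O)c(Oc2c(OC)cc(Oc3c(OC)cc(OC)cc3OC)c(-c3c(OC)cc(OC)cc3OC)c2OC)c1
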